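## The problem

Target 25 is a (3R)-isoflavan. Ring A, a phloroglucinol nucleus, is fused to the saturated pyran ring C, and C3 of ring C carries ring B, a phenol fused to a 2,2-dimethyl-2H-pyran (a 5-hydroxy-2,2-dimethyl-2H-chromen-8-yl group). Ring A holds three meta-related oxygens of different kind: O1 at C8a inside ring C, a methyl ether at C5 and a free hydroxyl at C7. A synthesis must tell them apart and attach C4 to the one carbon, C4a, that lies between C8a and C5. The only stereocentre is C3, a benzylic CH between two methylene groups. Nothing in the molecule can direct it, so it must come from a reagent-, catalyst- or enzyme-controlled reaction on a prochiral 2-aryl three-carbon unit. It should never sit next to a carbonyl group late in the route, where an α-aryl centre would epimerise. The fragile parts are the 2,2-dimethylchromene, which is lost on hydrogenation and opened or hydrated by strong acid, and two electron-rich phenols. Benzyl ethers and acid-labile phenol protection are therefore unattractive, and the last step should be a fluoride desilylation. The feature that invites the key step is that C8a–O1 and C4a–C4 sit on adjacent carbons of ring A with the C5 methoxy group directly beside C4a. That is the pattern left when an oxygen nucleophile adds to a 3-methoxyaryne at the carbon remote from the methoxy group and the aryl anion beside the methoxy group is then alkylated. The chain O1–C2–C3–C4 can supply both the oxygen nucleophile and the carbon electrophile.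

## Retrosynthesis

**25 from 24.** The two phenols are masked as triisopropylsilyl ethers in 24. Only two O–Si bonds are cut, by fluoride, which leaves the chromene untouched. Benzyl ethers would need hydrogenolysis and methoxymethyl ethers would need acid, and both endanger the chromene. The bulky silyl group also survives organolithium, amine and alkoxide reagents earlier in the route.

**24 from 9 and 20.** O1–C8a and C4–C4a are cut together. This is ring C taken off ring A in one operation: an aryne 22 (from silyl triflate 9) accepts the alkoxide 21 of chloro alcohol 20 at C8a, and the aryl anion 23 at C4a closes onto the chloromethyl carbon. Cutting only O1–C8a would leave a later Friedel–Crafts closure that cannot choose between the two ortho carbons of ring A. Cutting O1–C2 and C4–C4a needs a halogenated ring A and two separate steps. The double cut reduces the target to a benzene with three oxygens and a C3 chain that already carries ring B and the stereocentre. The forward reaction must add at the correct aryne carbon, must run without any proton source so that 23 lives long enough to alkylate, and must capture the aryne faster than 21 closes to an oxetane.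

**9 from 1 via 2, 3 and 7.** The C–Si and O–S bonds of 9 are cut back to carbamate 3 of the monosilylated 5-methoxyresorcinol 2. The carbamate and the methoxy group cooperate to direct lithiation to the carbon between them, and the silyl ether shields the other side. Bromination of phenol 2 followed by a retro-Brook shift would have to choose among three activated positions. The symmetry of 1 means only mono- versus bis-silylation needs handling.

**20 from 17 via 18 and 19.** The stereocentre is traced to the prochiral diol 17. A lipase acetylates one enantiotopic arm (18), the arm left free becomes the chloride (19), and the acetate is removed (20). Chloride is preferred to bromide or sulfonate because the alkoxide of 20 must not cyclise before it meets the aryne. The forward sequence must avoid 1,3-acyl migration in 18, which would racemise it.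

**17 from 14 and 15 via 16.** The C3–C1′ bond is cut to bromide 14 and diethyl malonate 15 (Pd-catalysed α-arylation), followed by reduction of 16. This brings in the whole C2–C3–C4 unit in one coupling and gives the two arms as equal hydroxymethyl groups, the form an enzyme can differentiate.

**14 from 10 and 12 via 11 and 13.** The pyran of ring B is opened to aryl propargyl ether 13 (Claisen rearrangement, hydrogen shift, electrocyclisation), made from phenol 11 and chloride 12. Phenol 11 is 4-bromoresorcinol 10 silylated at its less hindered hydroxyl. The bromine blocks one ortho position, so the pyran can only fuse at the carbon between the two oxygens, and the same bromine later serves as the coupling handle.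

## Roads not taken

**Alternative 1:** Cut C3–C1′ and C4–C4a, with boron standing in for C2. The boron ate complex from vinylboronic acid pinacol ester A3 and the ring-B aryllithium A4 (from 14 by bromine–lithium exchange) would react with the ring-A triflate A2, Pd(OAc)2 and a chiral ferrocene-based bisphosphine. Oxidative addition of A2 to zerovalent palladium gives an aryl palladium cation that binds the vinyl group and triggers 1,2-migration of the ring-B aryl group from boron to carbon. Reductive elimination forms C4–C4a and gives the (R)-boronate A1.
- Merits: the catalyst sets C3 while joining three pieces, either sense is available by choice of ligand, and the reaction type is established for aryl migrating groups and aryl triflates.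
- Weak points: A2 is electron-rich and substituted at both ortho positions, the worst case for oxidative addition and for the crowded migration step. Because its triflate sits on C4a, ring A needs a fourth oxygen, so a 1,2,3,5-tetraoxygenated benzene with four different oxygen substituents must be made. After A1 there remain a one-carbon homologation with oxidation, removal of the methoxymethyl ether with acid in the presence of the chromene, a Mitsunobu closure of ring C and the desilylation.
- Comparison: this road is better in the source of chirality and in precedent for its key step. The chosen plan answers with a simpler ring-A partner (three oxygens, the triflate on the carbon that will carry O1), with ring C formed directly at its final oxidation level, and with no acidic step.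

**Alternative 2:** Cut C4a–C5 and C8–C8a, so that ring A is built and not bought. Heating the chiral siloxyalkyne A6 with 3-(allyloxy)cyclobutenone A7 would open the cyclobutenone to a vinylketene, add it to the alkyne, reopen the new four-membered ring and close the resulting dienylketene to the phenol A5 (Danheiser benzannulation).
- Merits: every ring-A substituent is placed by construction, with no question of aryne regiochemistry, and the three oxygens emerge chemically distinct (free hydroxyl, allyl ether, silyl ether).
- Weak points: A6 is a moisture-sensitive alkynyl silyl ether that needs an ester homologation on a chain already carrying the stereocentre, so the asymmetric step is not saved, only moved. In A5 the silyl ethers at C8a and C4′ cannot be told apart. Methylation, desilylation, Mitsunobu closure and deallylation still follow, giving a long linear sequence.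
- Comparison: each step is of a known type, which the chosen plan cannot claim for its key step. The chosen plan is much shorter and convergent, and it does not construct a benzene ring that can be bought.

**Alternative 3:** Cut C3–C4 and O1–C2, with C2 as a carbonyl carbon. The ortho-quinone methide A11, released from sulfone A9 by Cs2CO3, would be trapped by the isothiourea-bound enolate of the ring-B arylacetic acid A10 (activated with pivaloyl chloride) to give the (3R)-3-arylchroman-2-one A8.
- Merits: catalytic, convergent, the sense of induction is selectable, and the reaction type is known for aryl acetic acids.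
- Weak points: A11 has no substituent on its methylene carbon and should oligomerise readily. The new centre in A8 is both benzylic and α to a lactone carbonyl, so it can racemise by enolisation in the basic medium. A8 must be reduced and ring C closed again by Mitsunobu etherification. A9 needs a carbon substituent placed on ring A between hydroxyl and methoxy, one of three activated positions.
- Comparison: the step count is similar and precedent is closer, so this road would rival the chosen one if the enantiopurity held. The chosen plan never places C3 beside a carbonyl group and forms ring C once, at the right oxidation level.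

Key step: step 13

Assumption: in the acylation mode the lipase is taken to leave free the hydroxymethyl arm of 17 that corresponds to the (S)-monoacetate 18. This preference is empirical for a new 2-aryl-1,3-diol, and the fallback for step 10 uses a catalyst whose sense can be chosen.

## Route

Step 1
Reactants: 1 5-methoxyresorcinol
Product: 2 3-methoxy-5-(triisopropylsilyloxy)phenol
Conditions: TIPSCl (1 equiv), imidazole, DMF, 0 °C to rt; chromatographic separation from diol and bis-ether
Reagents that add atoms: triisopropylsilyl chloride, CC(C)[Si](Cl)(C(C)C)C(C)C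
Why: Statistical monosilylation of a symmetrical diol, so only mono- versus bis-silylation has to be handled and both side fractions can be recycled; the bulky silyl ether later survives organolithiums, amines and alkoxides and blocks lithiation on its side.

Step 2
Reactants: 2 3-methoxy-5-(triisopropylsilyloxy)phenol
Product: 3 3-methoxy-5-(triisopropylsilyloxy)phenyl N-isopropylcarbamate
Conditions: i-PrNCO, Et3N (cat.), CH2Cl2, rt
Reagents that add atoms: isopropyl isocyanate, CC(C)N=C=O
Why: Base-catalysed addition of a phenol to an isocyanate (carbamoylation) installs a secondary carbamate that directs ortho-metalation and can later be removed under mild amine conditions.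

Step 3
Reactants: 3 3-methoxy-5-(triisopropylsilyloxy)phenyl N-isopropylcarbamate
Product: 7 3-methoxy-5-(triisopropylsilyloxy)-2-(trimethylsilyl)phenyl N-isopropylcarbamate, via N-silyl carbamate 4 (not isolated), via aryllithium 5 (not isolated), via N-silyl C-silyl carbamate 6 (not isolated)
Conditions: TBSOTf, TMEDA, Et2O, 0 °C to rt; n-BuLi, TMEDA, −78 °C; TMSCl, −78 °C to rt; aq. NaHSO4 work-up
Reagents that add atoms: chlorotrimethylsilane, C[Si](C)(C)Cl (tert-butyldimethylsilyl triflate, CC(C)(C)[Si](C)(C)OS(=O)(=O)C(F)(F)F, supplies only the N-silyl group carried by 4 to 6)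
Why: Directed ortho-metalation: after N-silylation in the flask the O-carbamate and the methoxy group cooperate to direct n-BuLi to the carbon between them, while the other ortho carbon is shielded by the bulky silyl ether; the aryllithium is silylated by TMSCl and the N-silyl group is lost on acidic work-up.

Step 4
Reactants: 7 3-methoxy-5-(triisopropylsilyloxy)-2-(trimethylsilyl)phenyl N-isopropylcarbamate
Product: 9 3-methoxy-5-(triisopropylsilyloxy)-2-(trimethylsilyl)phenyl trifluoromethanesulfonate, via silyl phenol 8 (not isolated)
Conditions: DBU, Et2NH, MeCN, 40 °C; then PhNTf2, rt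
Reagents that add atoms: N-phenylbis(trifluoromethanesulfonimide), O=S(=O)(N(c1ccccc1)S(=O)(=O)C(F)(F)F)C(F)(F)F
Why: E1cB cleavage of the deprotonated secondary carbamate (the expelled isocyanate is trapped by Et2NH as a urea) frees the hindered phenoxide, which is sulfonylated in the same flask by PhNTf2; the mild base spares the aryl silyl ether and the aryl–silicon bond.

Step 5
Reactants: 10 4-bromoresorcinol
Product: 11 2-bromo-5-(triisopropylsilyloxy)phenol
Conditions: TIPSCl (1.05 equiv), imidazole, CH2Cl2, 0 °C to rt
Reagents that add atoms: triisopropylsilyl chloride, CC(C)[Si](Cl)(C(C)C)C(C)C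
Why: Sterically controlled silylation: the bulky chlorosilane should take the hydroxyl para to bromine and leave the one flanked by bromine, which is the later pyran oxygen.

Step 6
Reactants: 11 2-bromo-5-(triisopropylsilyloxy)phenol; 12 3-chloro-3-methylbut-1-yne
Product: 13 1-bromo-2-[(2-methylbut-3-yn-2-yl)oxy]-4-(triisopropylsilyloxy)benzene
Conditions: CuCl2·2H2O (cat.), DBU, MeCN, 0 °C
Reagents that add atoms: none
Why: Copper-catalysed propargylic substitution (through a copper acetylide/allenylidene) O-alkylates phenols with tertiary propargylic chlorides under mild base, where a direct SN2 reaction is impossible.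

Step 7
Reactants: 13 1-bromo-2-[(2-methylbut-3-yn-2-yl)oxy]-4-(triisopropylsilyloxy)benzene
Product: 14 8-bromo-2,2-dimethyl-5-(triisopropylsilyloxy)-2H-chromene
Conditions: xylenes, 140 °C
Reagents that add atoms: none
Why: Aromatic propargyl Claisen rearrangement, 1,5-hydrogen shift and oxa-6π electrocyclisation give the 2,2-dimethylchromene; bromine blocks one ortho position, so only the carbon between the two oxygens can receive the side chain.

Step 8
Reactants: 14 8-bromo-2,2-dimethyl-5-(triisopropylsilyloxy)-2H-chromene; 15 diethyl malonate
Product: 16 diethyl 2-[2,2-dimethyl-5-(triisopropylsilyloxy)-2H-chromen-8-yl]malonate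
Conditions: Pd(OAc)2 (cat.), P(t-Bu)3·HBF4 (cat.), K3PO4, toluene, 80 °C
Reagents that add atoms: none
Why: Pd-catalysed α-arylation of a malonate (oxidative addition of the bromide to zerovalent palladium, enolate exchange, reductive elimination); the bulky electron-rich phosphine copes with electron-rich ortho-substituted bromides, and the cyclic cis-alkene is a poor Heck acceptor.

Step 9
Reactants: 16 diethyl 2-[2,2-dimethyl-5-(triisopropylsilyloxy)-2H-chromen-8-yl]malonate
Product: 17 2-[2,2-dimethyl-5-(triisopropylsilyloxy)-2H-chromen-8-yl]propane-1,3-diol
Conditions: LiAlH4, THF, 0 °C to rt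
Reagents that add atoms: none
Why: Hydride reduction of both esters gives the prochiral 1,3-diol; the aryl silyl ether and the chromene double bond are inert to LiAlH4 at this temperature.

Step 10
Reactants: 17 2-[2,2-dimethyl-5-(triisopropylsilyloxy)-2H-chromen-8-yl]propane-1,3-diol
Product: 18 (S)-2-[2,2-dimethyl-5-(triisopropylsilyloxy)-2H-chromen-8-yl]-3-hydroxypropyl acetate
Conditions: Burkholderia cepacia lipase (immobilised), vinyl acetate, t-BuOMe, 25 °C
Reagents that add atoms: vinyl acetate, CC(=O)OC=C
Why: Enzymatic desymmetrisation by irreversible lipase-catalysed transesterification with an enol ester; the enzyme acylates one enantiotopic hydroxymethyl arm and thereby sets the C3 stereocentre, and slight over-acylation to the diacetate removes the minor enantiomer.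

Step 11
Reactants: 18 (S)-2-[2,2-dimethyl-5-(triisopropylsilyloxy)-2H-chromen-8-yl]-3-hydroxypropyl acetate
Product: 19 (R)-3-chloro-2-[2,2-dimethyl-5-(triisopropylsilyloxy)-2H-chromen-8-yl]propyl acetate
Conditions: PPh3, CCl4, CH2Cl2, 0 °C to rt
Reagents that add atoms: carbon tetrachloride, ClC(Cl)(Cl)Cl
Why: Appel chlorination: chloride displaces the alkoxyphosphonium ion at the primary carbon in an SN2 step under neutral conditions, which avoids the 1,3-acetyl migration that would racemise 18; the stereocentre is untouched and its descriptor changes only through the priority rules.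

Step 12
Reactants: 19 (R)-3-chloro-2-[2,2-dimethyl-5-(triisopropylsilyloxy)-2H-chromen-8-yl]propyl acetate
Product: 20 (R)-3-chloro-2-[2,2-dimethyl-5-(triisopropylsilyloxy)-2H-chromen-8-yl]propan-1-ol
Conditions: K2CO3 (cat.), MeOH, 0 °C
Reagents that add atoms: none
Why: Base-catalysed transesterification (methanolysis) of the acetate; at 0 °C with catalytic carbonate neither 4-exo-tet closure of the chloro alcohol nor cleavage of the aryl triisopropylsilyl ether should compete.

Step 13
Reactants: 20 (R)-3-chloro-2-[2,2-dimethyl-5-(triisopropylsilyloxy)-2H-chromen-8-yl]propan-1-ol; 9 3-methoxy-5-(triisopropylsilyloxy)-2-(trimethylsilyl)phenyl trifluoromethanesulfonate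
Product: 24 (3R)-3-[2,2-dimethyl-5-(triisopropylsilyloxy)-2H-chromen-8-yl]-5-methoxy-7-(triisopropylsilyloxy)chroman, via potassium alkoxide 21 (not isolated), via aryne 22 (not isolated), via aryl anion 23 (not isolated)
Conditions: KH, 18-crown-6, THF, 0 °C; then Cs2CO3, 9 (1.5 equiv, slow addition), THF–toluene, 0 °C to rt
Reagents that add atoms: none
Why: Proposed new method: KH turns 20 into alkoxide 21 with hydrogen as the only by-product, so that no O–H or N–H acid is left in the flask, and Cs2CO3 with 18-crown-6 removes the trimethylsilyl group of 9 so that triflate leaves and aryne 22 forms without fluoride, which the two aryl silyl ethers would not tolerate. Alkoxide 21 adds to the aryne carbon remote from the methoxy group (the later C8a), because an inductively distorted 3-alkoxyaryne is attacked where the charge then develops on the carbon next to oxygen, and aryl anion 23 results with its charge at C4a. Anion 23 displaces chloride from C4 in an intramolecular SN2 reaction, a 6-exo-tet closure of ring C with the geometry of a Parham cyclialkylation. The closest known reaction types are the insertion of arynes into the C–O bond of epoxides, where the aryl anion of an oxygen adduct also alkylates intramolecularly, and the Parham cyclisation of ortho-metalated aryl ethers onto tethered primary halides; alkoxide addition to an aryne coupled with C-alkylation by a tethered halide has not been shown. No stereocentre is formed: C3 lies between the two reacting ends, neither bond change involves it, and the R centre of 20 appears as 3R in 24. Three selectivities are needed: the site of addition, secured by the methoxy group beside the aryne; C-alkylation of 23 ahead of protonation, secured by the aprotic medium and the intramolecular electrophile; and aryne capture ahead of 4-exo-tet closure of 21 to the achiral 3-aryloxetane, secured by chloride as a deliberately poor leaving group and by the low temperature. Slow addition of 9 keeps 22 dilute, so that 23 meets its own chloride before a second aryne or a triflate group of 9.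

Step 14
Reactants: 24 (3R)-3-[2,2-dimethyl-5-(triisopropylsilyloxy)-2H-chromen-8-yl]-5-methoxy-7-(triisopropylsilyloxy)chroman
Product: 25 (3R)-3-(5-hydroxy-2,2-dimethyl-2H-chromen-8-yl)-5-methoxychroman-7-ol
Conditions: Bu4NF, AcOH, THF, 0 °C
Reagents that add atoms: none
Why: Fluoride-induced desilylation of both aryl silyl ethers; the AcOH buffer keeps the electron-rich phenols protonated, and the chromene and the C3 centre are inert to these conditions.

## Compound list

1 | 5-methoxyresorcinol | COc1cc(O)cc(O)c1 | starting material
2 | 3-methoxy-5-(triisopropylsilyloxy)phenol | COc1cc(O)cc(O[Si](C(C)C)(C(C)C)C(C)C)c1 | intermediate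
3 | 3-methoxy-5-(triisopropylsilyloxy)phenyl N-isopropylcarbamate | COc1cc(OC(=O)NC(C)C)cc(O[Si](C(C)C)(C(C)C)C(C)C)c1 | intermediate
4 | 3-methoxy-5-(triisopropylsilyloxy)phenyl N-(tert-butyldimethylsilyl)-N-isopropylcarbamate | COc1cc(OC(=O)N(C(C)C)[Si](C)(C)C(C)(C)C)cc(O[Si](C(C)C)(C(C)C)C(C)C)c1 | intermediate
5 | 2-lithio derivative of 4 (lithium on the carbon between carbamate oxygen and methoxy) | COc1cc(O[Si](C(C)C)(C(C)C)C(C)C)cc(OC(=O)N(C(C)C)[Si](C)(C)C(C)(C)C)c1[Li] | intermediate
6 | 3-methoxy-5-(triisopropylsilyloxy)-2-(trimethylsilyl)phenyl N-(tert-butyldimethylsilyl)-N-isopropylcarbamate | COc1cc(O[Si](C(C)C)(C(C)C)C(C)C)cc(OC(=O)N(C(C)C)[Si](C)(C)C(C)(C)C)c1[Si](C)(C)C | intermediate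
7 | 3-methoxy-5-(triisopropylsilyloxy)-2-(trimethylsilyl)phenyl N-isopropylcarbamate | COc1cc(O[Si](C(C)C)(C(C)C)C(C)C)cc(OC(=O)NC(C)C)c1[Si](C)(C)C | intermediate
8 | 3-methoxy-5-(triisopropylsilyloxy)-2-(trimethylsilyl)phenol | COc1cc(O[Si](C(C)C)(C(C)C)C(C)C)cc(O)c1[Si](C)(C)C | intermediate
9 | 3-methoxy-5-(triisopropylsilyloxy)-2-(trimethylsilyl)phenyl trifluoromethanesulfonate | COc1cc(O[Si](C(C)C)(C(C)C)C(C)C)cc(OS(=O)(=O)C(F)(F)F)c1[Si](C)(C)C | intermediate
10 | 4-bromoresorcinol | Oc1ccc(Br)c(O)c1 | starting material
11 | 2-bromo-5-(triisopropylsilyloxy)phenol | Oc1cc(O[Si](C(C)C)(C(C)C)C(C)C)ccc1Br | intermediate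
12 | 3-chloro-3-methylbut-1-yne | CC(C)(Cl)C#C | starting material
13 | 1-bromo-2-[(2-methylbut-3-yn-2-yl)oxy]-4-(triisopropylsilyloxy)benzene | C#CC(C)(C)Oc1cc(O[Si](C(C)C)(C(C)C)C(C)C)ccc1Br | intermediate
14 | 8-bromo-2,2-dimethyl-5-(triisopropylsilyloxy)-2H-chromene | CC1(C)C=Cc2c(O[Si](C(C)C)(C(C)C)C(C)C)ccc(Br)c2O1 | intermediate
15 | diethyl malonate | CCOC(=O)CC(=O)OCC | starting material
16 | diethyl 2-[2,2-dimethyl-5-(triisopropylsilyloxy)-2H-chromen-8-yl]malonate | CCOC(=O)C(C(=O)OCC)c1ccc(O[Si](C(C)C)(C(C)C)C(C)C)c2C=CC(C)(C)Oc12 | intermediate
17 | 2-[2,2-dimethyl-5-(triisopropylsilyloxy)-2H-chromen-8-yl]propane-1,3-diol | OCC(CO)c1ccc(O[Si](C(C)C)(C(C)C)C(C)C)c2C=CC(C)(C)Oc12 | intermediate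
18 | (S)-2-[2,2-dimethyl-5-(triisopropylsilyloxy)-2H-chromen-8-yl]-3-hydroxypropyl acetate | CC(=O)OC[C@@H](c1ccc(O[Si](C(C)C)(C(C)C)C(C)C)c2C=CC(C)(C)Oc12)CO | intermediate
19 | (R)-3-chloro-2-[2,2-dimethyl-5-(triisopropylsilyloxy)-2H-chromen-8-yl]propyl acetate | CC(=O)OC[C@@H](c1ccc(O[Si](C(C)C)(C(C)C)C(C)C)c2C=CC(C)(C)Oc12)CCl | intermediate
20 | (R)-3-chloro-2-[2,2-dimethyl-5-(triisopropylsilyloxy)-2H-chromen-8-yl]propan-1-ol | ClC[C@H](c1ccc(O[Si](C(C)C)(C(C)C)C(C)C)c2C=CC(C)(C)Oc12)CO | intermediate
21 | potassium alkoxide of 20 | ClC[C@H](c1ccc(O[Si](C(C)C)(C(C)C)C(C)C)c2C=CC(C)(C)Oc12)C[O-].[K+] | intermediate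
22 | 3-methoxy-5-(triisopropylsilyloxy)benzyne (1,2-didehydro-3-methoxy-5-(triisopropylsilyloxy)benzene) | COC1=CC(O[Si](C(C)C)(C(C)C)C(C)C)=CC#C1 | intermediate
23 | potassium aryl anion: (R)-3-chloro-2-arylpropyl ether of ring A with the negative charge on the carbon between the ether oxygen and the methoxy group | COc1cc(O[Si](C(C)C)(C(C)C)C(C)C)cc(OC[C@H](CCl)c2ccc(O[Si](C(C)C)(C(C)C)C(C)C)c3C=CC(C)(C)Oc23)[c-]1.[K+] | intermediate
24 | (3R)-3-[2,2-dimethyl-5-(triisopropylsilyloxy)-2H-chromen-8-yl]-5-methoxy-7-(triisopropylsilyloxy)chroman | COc1cc(O[Si](C(C)C)(C(C)C)C(C)C)cc2c1C[C@H](c1ccc(O[Si](C(C)C)(C(C)C)C(C)C)c3C=CC(C)(C)Oc13)CO2 | intermediate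
25 | (3R)-3-(5-hydroxy-2,2-dimethyl-2H-chromen-8-yl)-5-methoxychroman-7-ol | COc1cc(O)cc2c1C[C@H](c1ccc(O)c3c1OC(C)(C)C=C3)CO2 | target

## Step count and risks

Total step count: 14. Longest linear sequence: 10 steps (steps 5 to 14, from 10 to 25). The branch to 9 has 4 steps (steps 1 to 4).

**Step 13 (key step, proposed new method).** Three things are most likely to go wrong.
- Aryl anion 23 may be quenched before ring closure, by proton transfer from traces of water, from the crown ether or from the benzylic C3–H followed by loss of chloride. This would leave an open-chain aryl ether.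
- Alkoxide 21 may be consumed by silyl transfer from 9 or from an aryl silyl ether. The trimethylsilyl ether would return 20 on work-up, so this costs conversion but not material.
- Alkoxide 21 may close to the oxetane or eliminate HCl before aryne is available.

The fallback separates the two bond formations and uses known chemistry. It sets out from carbamate 3 and chloro alcohol 20.
- Carbamate 3 is N-silylated and ortho-lithiated exactly as in step 3 (through 4 and 5). Quenching with iodine gives 2-iodo-3-methoxy-5-(triisopropylsilyloxy)phenyl N-(tert-butyldimethylsilyl)-N-isopropylcarbamate F1 in the flask, and acidic work-up gives 2-iodo-3-methoxy-5-(triisopropylsilyloxy)phenyl N-isopropylcarbamate F2.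
- DBU and Et2NH in MeCN free 2-iodo-3-methoxy-5-(triisopropylsilyloxy)phenol F3.
- Mitsunobu etherification of F3 with 20 (PPh3, diisopropyl azodicarboxylate, THF) forms the O1–C2 bond and gives (R)-8-[1-chloro-3-[2-iodo-3-methoxy-5-(triisopropylsilyloxy)phenoxy]propan-2-yl]-2,2-dimethyl-5-(triisopropylsilyloxy)-2H-chromene F4.
- Iodine–lithium exchange with t-BuLi in THF at −100 °C and slow warming lets the aryllithium close ring C by the same 6-exo-tet displacement of chloride (Parham cyclialkylation). The sequence rejoins the route at 24.

**Step 10.** The most likely failure is poor or reversed discrimination of the two hydroxymethyl arms, because the aryl group is bulky and carries an ortho oxygen. Acyl migration in 18 could erode the ee further. The fallback sets out from diol 17 and uses a dinuclear zinc catalyst (Et2Zn and a ProPhenol ligand of the enantiomeric series that gives the needed sense) with vinyl benzoate. This gives (S)-2-[2,2-dimethyl-5-(triisopropylsilyloxy)-2H-chromen-8-yl]-3-hydroxypropyl benzoate F5. Appel chlorination gives (R)-3-chloro-2-[2,2-dimethyl-5-(triisopropylsilyloxy)-2H-chromen-8-yl]propyl benzoate F6, and methanolysis with K2CO3 rejoins the route at 20.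

**Step 9.** The most likely failure is deprotonation of the acidic malonate C–H by hydride. The enolate is reduced sluggishly and, after the first reduction, can expel alkoxide towards 2-arylallyl alcohol. The fallback sets out from bromide 14 and avoids a doubly activated C–H. Pd-catalysed α-arylation of tert-butyl acetate (LiN(SiMe3)2, Pd(dba)2, P(t-Bu)3, toluene) gives tert-butyl 2-[2,2-dimethyl-5-(triisopropylsilyloxy)-2H-chromen-8-yl]acetate F7. Enolisation with lithium diisopropylamide and an aldol reaction with formaldehyde give racemic tert-butyl 2-[2,2-dimethyl-5-(triisopropylsilyloxy)-2H-chromen-8-yl]-3-hydroxypropanoate F8. LiAlH4 reduction rejoins the route at 17.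

**Step 7.** The most likely failure is a slow sigmatropic shift into the crowded carbon between the ether oxygen and the bulky silyl ether. That would let the tertiary propargyl ether fragment back to 11 or cyclise to five-membered by-products. The fallback sets out from phenol 11 and builds the pyran by condensation instead of rearrangement. Heating 11 with 3-methylbut-2-enal, PhB(OH)2 and AcOH in toluene with removal of water forms 8-bromo-4-(2-methylprop-1-enyl)-2-phenyl-5-(triisopropylsilyloxy)-4H-1,3,2-benzodioxaborinine F9 in the flask. On further heating F9 loses the boron unit and closes by 6π electrocyclisation, rejoining the route at 14.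

## Further compounds

F1 | step 13 | 2-iodo-3-methoxy-5-(triisopropylsilyloxy)phenyl N-(tert-butyldimethylsilyl)-N-isopropylcarbamate | COc1cc(O[Si](C(C)C)(C(C)C)C(C)C)cc(OC(=O)N(C(C)C)[Si](C)(C)C(C)(C)C)c1I
F2 | step 13 | 2-iodo-3-methoxy-5-(triisopropylsilyloxy)phenyl N-isopropylcarbamate | COc1cc(O[Si](C(C)C)(C(C)C)C(C)C)cc(OC(=O)NC(C)C)c1I
F3 | step 13 | 2-iodo-3-methoxy-5-(triisopropylsilyloxy)phenol | COc1cc(O[Si](C(C)C)(C(C)C)C(C)C)cc(O)c1I
F4 | step 13 | (R)-8-[1-chloro-3-[2-iodo-3-methoxy-5-(triisopropylsilyloxy)phenoxy]propan-2-yl]-2,2-dimethyl-5-(triisopropylsilyloxy)-2H-chromene | COc1cc(O[Si](C(C)C)(C(C)C)C(C)C)cc(OC[C@H](CCl)c2ccc(O[Si](C(C)C)(C(C)C)C(C)C)c3C=CC(C)(C)Oc23)c1I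
F5 | step 10 | (S)-2-[2,2-dimethyl-5-(triisopropylsilyloxy)-2H-chromen-8-yl]-3-hydroxypropyl benzoate | O=C(OC[C@@H](c1ccc(O[Si](C(C)C)(C(C)C)C(C)C)c2C=CC(C)(C)Oc12)CO)c1ccccc1
F6 | step 10 | (R)-3-chloro-2-[2,2-dimethyl-5-(triisopropylsilyloxy)-2H-chromen-8-yl]propyl benzoate | O=C(OC[C@@H](c1ccc(O[Si](C(C)C)(C(C)C)C(C)C)c2C=CC(C)(C)Oc12)CCl)c1ccccc1
F7 | step 9 | tert-butyl 2-[2,2-dimethyl-5-(triisopropylsilyloxy)-2H-chromen-8-yl]acetate | CC(C)(C)OC(=O)Cc1ccc(O[Si](C(C)C)(C(C)C)C(C)C)c2C=CC(C)(C)Oc12
F8 | step 9 | tert-butyl 2-[2,2-dimethyl-5-(triisopropylsilyloxy)-2H-chromen-8-yl]-3-hydroxypropanoate (racemic) | CC(C)(C)OC(=O)C(CO)c1ccc(O[Si](C(C)C)(C(C)C)C(C)C)c2C=CC(C)(C)Oc12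
F9 | step 7 | 8-bromo-4-(2-methylprop-1-enyl)-2-phenyl-5-(triisopropylsilyloxy)-4H-1,3,2-benzodioxaborinine (racemic) | CC(C)=CC1OB(c2ccccc2)Oc2c(Br)ccc(O[Si](C(C)C)(C(C)C)C(C)C)c12
A1 | alternative 1 | 2-[(1R)-1-[2,2-dimethyl-5-(triisopropylsilyloxy)-2H-chromen-8-yl]-2-[2-methoxy-6-(methoxymethoxy)-4-(triisopropylsilyloxy)phenyl]ethyl]-4,4,5,5-tetramethyl-1,3,2-dioxaborolane | COc1cc(O[Si](C(C)C)(C(C)C)C(C)C)cc(OCOC)c1C[C@H](c1ccc(O[Si](C(C)C)(C(C)C)C(C)C)c2C=CC(C)(C)Oc12)B1OC(C)(C)C(C)(C)O1
A2 | alternative 1 | 2-methoxy-6-(methoxymethoxy)-4-(triisopropylsilyloxy)phenyl trifluoromethanesulfonate | COc1cc(O[Si](C(C)C)(C(C)C)C(C)C)cc(OCOC)c1OS(=O)(=O)C(F)(F)F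
A3 | alternative 1 | vinylboronic acid pinacol ester | C=CB1OC(C)(C)C(C)(C)O1
A4 | alternative 1 | 8-lithio-2,2-dimethyl-5-(triisopropylsilyloxy)-2H-chromene | [Li]c1ccc(O[Si](C(C)C)(C(C)C)C(C)C)c2C=CC(C)(C)Oc12
A5 | alternative 2 | 2-[(2R)-3-(tert-butyldimethylsilyloxy)-2-[2,2-dimethyl-5-(triisopropylsilyloxy)-2H-chromen-8-yl]propyl]-5-(allyloxy)-3-(triisopropylsilyloxy)phenol | Oc1cc(OCC=C)cc(O[Si](C(C)C)(C(C)C)C(C)C)c1C[C@H](c1ccc(O[Si](C(C)C)(C(C)C)C(C)C)c2C=CC(C)(C)Oc12)CO[Si](C)(C)C(C)(C)C
A6 | alternative 2 | (R)-8-[1-(tert-butyldimethylsilyloxy)-5-(triisopropylsilyloxy)pent-4-yn-2-yl]-2,2-dimethyl-5-(triisopropylsilyloxy)-2H-chromene | CC(C)[Si](OC#CC[C@H](c1ccc(O[Si](C(C)C)(C(C)C)C(C)C)c2C=CC(C)(C)Oc12)CO[Si](C)(C)C(C)(C)C)(C(C)C)C(C)C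
A7 | alternative 2 | 3-(allyloxy)cyclobut-2-en-1-one | O=C1CC(OCC=C)=C1
A8 | alternative 3 | (3R)-3-[2,2-dimethyl-5-(triisopropylsilyloxy)-2H-chromen-8-yl]-5-methoxy-7-(triisopropylsilyloxy)chroman-2-one | COc1cc(O[Si](C(C)C)(C(C)C)C(C)C)cc2c1C[C@H](c1ccc(O[Si](C(C)C)(C(C)C)C(C)C)c3C=CC(C)(C)Oc13)C(=O)O2
A9 | alternative 3 | 3-methoxy-2-[(4-methylphenyl)sulfonylmethyl]-5-(triisopropylsilyloxy)phenol | COc1cc(O[Si](C(C)C)(C(C)C)C(C)C)cc(O)c1CS(=O)(=O)c1ccc(C)cc1
A10 | alternative 3 | 2-[2,2-dimethyl-5-(triisopropylsilyloxy)-2H-chromen-8-yl]acetic acid | OC(=O)Cc1ccc(O[Si](C(C)C)(C(C)C)C(C)C)c2C=CC(C)(C)Oc12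
A11 | alternative 3 | 5-methoxy-6-methylidene-3-(triisopropylsilyloxy)cyclohexa-2,4-dien-1-one | C=C1C(=O)C=C(O[Si](C(C)C)(C(C)C)C(C)C)C=C1OC
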